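**Retrosynthetic overview**

1. The target is an 8-aryloxy-6-hydroxy-3-pentylisocoumarin. The three O-alkyl groups come off last (BBr3); before that the pyranone ring is closed by enol lactonisation of a benzyl ketone made by lateral lithiation of the ring A o-toluate and acylation with a hexanoyl unit.
2. The plan rests on ring B: the ether carbon C1' lies between C2'–OH and C6'–pentyl, the second oxygen sits on C4' para to C1', and C3'/C5' carry H. This is the pattern a vinylketene–alkoxyalkyne benzannulation delivers.
3. Ring B is therefore grown onto an existing aryl–O–C1' bond: diazo enone 9 and ethoxyacetylene form C2'–C3', C4'–C5' and C1'–C2' (photo-Wolff, [2+2], 4π opening, 6π closure), so the crowded C1' is never arylated.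
4. Diazo enone 9 comes from acid 7 (acid chloride, diazomethane). Acid 7 comes from the phenoxide of 4-O-methyl methyl orsellinate and the enol tosylate of allyl 2-formylheptanoate by vinylic substitution, then deallylation.
5. Ring order: ring A is bought (methyl orsellinate), ring B is formed in step 7, the pyranone ring in step 11.

Key step: step 7

Remark: 4 is drawn as the aldehyde tautomer (racemic at C2), although the hydroxymethylene enol should predominate; cyclobutenone 12 and dienone 14 are racemic transient species, and the target has no stereocentre.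

**Route**

Step 1
Reactants: 1 methyl orsellinate (methyl 2,4-dihydroxy-6-methylbenzoate)
Product: 2 methyl 2-hydroxy-4-methoxy-6-methylbenzoate
Conditions: MeI (1.05 equiv), K2CO3, acetone, rt
Reagents that add atoms: iodomethane, CI
Why: The 2-OH is hydrogen-bonded to the ester carbonyl and less acidic, so one equivalent of MeI should alkylate the 4-OH selectively (Williamson ether synthesis).

Step 2
Reactants: 3 allyl heptanoate (prop-2-en-1-yl heptanoate)
Product: 4 allyl 2-formylheptanoate
Conditions: LiN(iPr)2, THF, −78 °C; HCO2CH2CH=CH2, −78 → 0 °C; aq. HCl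
Reagents that add atoms: allyl formate, C=CCOC=O
Why: Crossed Claisen condensation of the preformed lithium ester enolate with a formate; the formyl donor carries the same allyl group, so any alkoxide exchange is degenerate, and the product is held as its enolate until the acidic quench.

Step 3
Reactants: 4 allyl 2-formylheptanoate
Product: 5 allyl (2E)-2-({[(4-methylphenyl)sulfonyl]oxy}methylidene)heptanoate
Conditions: TsCl, N-methylimidazole, Et3N, CH2Cl2, 0 °C
Reagents that add atoms: 4-methylbenzenesulfonyl chloride, Cc1ccc(cc1)S(Cl)(=O)=O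
Why: O-Sulfonylation of the enol form through the N-sulfonylimidazolium salt; the E enol tosylate is expected to predominate, and either geometry serves because step 4 passes through a freely rotating enolate.

Step 4
Reactants: 2 methyl 2-hydroxy-4-methoxy-6-methylbenzoate; 5 allyl (2E)-2-({[(4-methylphenyl)sulfonyl]oxy}methylidene)heptanoate
Product: 6 methyl 2-{[(1E)-3-oxo-2-pentyl-3-(prop-2-en-1-yloxy)prop-1-en-1-yl]oxy}-4-methoxy-6-methylbenzoate
Conditions: Cs2CO3, DMF, 50 °C
Reagents that add atoms: none
Why: Nucleophilic vinylic substitution by addition–elimination: the cesium phenoxide adds to the β-carbon of the acrylate and the ester enolate expels tosylate; the E enol ether (aryloxy anti to the ester) is the thermodynamically preferred isomer and is the one purified and carried on.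

Step 5
Reactants: 6 methyl 2-{[(1E)-3-oxo-2-pentyl-3-(prop-2-en-1-yloxy)prop-1-en-1-yl]oxy}-4-methoxy-6-methylbenzoate
Product: 7 (2E)-3-[5-methoxy-2-(methoxycarbonyl)-3-methylphenoxy]-2-pentylprop-2-enoic acid
Conditions: Pd(PPh3)4 (5 mol %), TolSO2Na, THF/MeOH, rt; then aq. HCl
Reagents that add atoms: none
Why: Tsuji–Trost deallylation: zerovalent palladium ionises only the allyl ester and the sulfinate captures the π-allyl fragment, so no hydroxide is needed and the β-aryloxyacrylate (open to conjugate addition–elimination by hydroxide) and the methyl benzoate stay intact.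

Step 6
Reactants: 7 (2E)-3-[5-methoxy-2-(methoxycarbonyl)-3-methylphenoxy]-2-pentylprop-2-enoic acid
Product: 9 methyl 2-{[(1E)-4-diazo-3-oxo-2-pentylbut-1-en-1-yl]oxy}-4-methoxy-6-methylbenzoate, via acid chloride 8 (not isolated)
Conditions: 1-chloro-N,N,2-trimethylprop-1-en-1-amine, CH2Cl2, 0 °C → rt; then CH2N2 (3 equiv), Et2O, 0 °C
Reagents that add atoms: diazomethane, C=[N+]=[N-]
Why: The α-chloroenamine makes the acid chloride without HCl, so the E enol ether should not isomerise; diazomethane is then acylated (first stage of the Arndt–Eistert sequence) and a second equivalent takes up HCl, while the trisubstituted push–pull alkene is a poor dipolarophile, so pyrazoline formation should be slow at 0 °C.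

Step 7
Reactants: 9 methyl 2-{[(1E)-4-diazo-3-oxo-2-pentylbut-1-en-1-yl]oxy}-4-methoxy-6-methylbenzoate; 10 ethoxyacetylene
Product: 15 methyl 2-(4-ethoxy-2-hydroxy-6-pentylphenoxy)-4-methoxy-6-methylbenzoate, via vinylketene 11 (not isolated), via vinylcyclobutenone 12 (not isolated), via dienylketene 13 (not isolated), via cyclohexadienone 14 (not isolated)
Conditions: 10 (3 equiv), ClCH2CH2Cl, hν (Hg lamp, Pyrex, >300 nm), rt; then 80 °C, sealed tube
Reagents that add atoms: none
Why: Irradiation above 300 nm, where the diazo ketone but hardly the benzoate absorbs, expels N2 and the alkenyl group migrates (photochemical Wolff rearrangement) to give vinylketene 11 with the E enol ether geometry retained. The nucleophilic CH terminus of ethoxyacetylene attacks the ketene carbonyl carbon and a [2+2] cycloaddition gives 3-ethoxy-4-alkenylcyclobutenone 12 (bonds C2'–C3' and C4'–C5'), which fixes the ethoxy group para to the aryloxy carbon. At 80 °C 12 opens by reversible 4π electrocyclic ring opening to dienylketene 13, which closes ring B by disrotatory 6π electrocyclisation (bond C1'–C2'), and dienone 14 tautomerises to phenol 15. The closest known reaction type is the Danheiser benzannulation of α-diazo enones and heteroaryl diazo ketones with alkoxy- and siloxyalkynes; the acyclic β-aryloxy vinylketene is a new substrate for this known cascade. No stereocentre survives, since the sp3 carbons of 12 and 14 are removed by ring opening and aromatisation. The step needs the [2+2] regiochemistry, which the polarisation of the ynol ether secures, and a fast 6π closure, which the E geometry helps by placing the aryloxy group outward on the diene terminus; the excess of 10 should let trapping of 11 outrun its side reactions.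

Step 8
Reactants: 15 methyl 2-(4-ethoxy-2-hydroxy-6-pentylphenoxy)-4-methoxy-6-methylbenzoate
Product: 16 methyl 2-(2,4-diethoxy-6-pentylphenoxy)-4-methoxy-6-methylbenzoate
Conditions: EtI, K2CO3, DMF, rt
Reagents that add atoms: iodoethane, CCI
Why: Williamson ethylation caps the only free phenol before the strong-base step; intermolecular O-alkylation at room temperature should outrun attack of the phenoxide on the hindered ester or a Smiles rearrangement.

Step 9
Reactants: 17 hexanoyl chloride
Product: 18 N-methoxy-N-methylhexanamide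
Conditions: MeNHOMe·HCl, Et3N, CH2Cl2, 0 °C → rt
Reagents that add atoms: N,O-dimethylhydroxylamine hydrochloride, CNOC.Cl
Why: Acylation of the hydroxylamine by the acid chloride (Weinreb amide formation).

Step 10
Reactants: 16 methyl 2-(2,4-diethoxy-6-pentylphenoxy)-4-methoxy-6-methylbenzoate; 18 N-methoxy-N-methylhexanamide
Product: 19 methyl 2-(2,4-diethoxy-6-pentylphenoxy)-4-methoxy-6-(2-oxoheptyl)benzoate
Conditions: LiN(iPr)2 (2 equiv), THF, −78 °C; then 18, −78 → 0 °C; aq. HCl
Reagents that add atoms: none
Why: Lateral (benzylic) lithiation of the o-toluate gives the ester-stabilised benzylic anion, which adds once to the amide because the chelated tetrahedral adduct persists until the quench (Weinreb ketone synthesis); the di-ortho-substituted ester resists self-condensation.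

Step 11
Reactants: 19 methyl 2-(2,4-diethoxy-6-pentylphenoxy)-4-methoxy-6-(2-oxoheptyl)benzoate
Product: 20 8-(2,4-diethoxy-6-pentylphenoxy)-6-methoxy-3-pentyl-1H-isochromen-1-one
Conditions: p-TsOH·H2O (0.2 equiv), toluene, 110 °C, MeOH distilled off
Reagents that add atoms: none
Why: Acid-catalysed enol lactonisation: the enol oxygen of the benzyl ketone attacks the neighbouring ester in a six-membered ring closure, and loss of methanol gives the conjugated isocoumarin.

Step 12
Reactants: 20 8-(2,4-diethoxy-6-pentylphenoxy)-6-methoxy-3-pentyl-1H-isochromen-1-one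
Product: 21 8-(2,4-dihydroxy-6-pentylphenoxy)-6-hydroxy-3-pentyl-1H-isochromen-1-one (target)
Conditions: BBr3 (6 equiv), CH2Cl2, −78 °C → rt; then H2O, 0 °C
Reagents that add atoms: none
Why: BBr3 cleaves alkyl aryl ethers by bromide attack on the O-alkyl carbon of the boron-complexed ether, so the methyl and both ethyl groups should leave, while the diaryl ether (no SN2 at an aryl carbon) and the lactone should survive a cold, non-basic work-up.

**Compound list**

1 | methyl orsellinate (methyl 2,4-dihydroxy-6-methylbenzoate) | COC(=O)c1c(C)cc(O)cc1O | starting material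
2 | methyl 2-hydroxy-4-methoxy-6-methylbenzoate | COC(=O)c1c(C)cc(OC)cc1O | intermediate
3 | allyl heptanoate | CCCCCCC(=O)OCC=C | starting material
4 | allyl 2-formylheptanoate (racemic; aldehyde/enol tautomers) | CCCCCC(C=O)C(=O)OCC=C | intermediate
5 | allyl (2E)-2-({[(4-methylphenyl)sulfonyl]oxy}methylidene)heptanoate | CCCCC/C(=C\OS(=O)(=O)c1ccc(C)cc1)C(=O)OCC=C | intermediate
6 | methyl 2-{[(1E)-3-oxo-2-pentyl-3-(prop-2-en-1-yloxy)prop-1-en-1-yl]oxy}-4-methoxy-6-methylbenzoate | CCCCC/C(=C\Oc1cc(OC)cc(C)c1C(=O)OC)C(=O)OCC=C | intermediate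
7 | (2E)-3-[5-methoxy-2-(methoxycarbonyl)-3-methylphenoxy]-2-pentylprop-2-enoic acid | CCCCC/C(=C\Oc1cc(OC)cc(C)c1C(=O)OC)C(=O)O | intermediate
8 | (2E)-3-[5-methoxy-2-(methoxycarbonyl)-3-methylphenoxy]-2-pentylprop-2-enoyl chloride | CCCCC/C(=C\Oc1cc(OC)cc(C)c1C(=O)OC)C(Cl)=O | intermediate
9 | methyl 2-{[(1E)-4-diazo-3-oxo-2-pentylbut-1-en-1-yl]oxy}-4-methoxy-6-methylbenzoate | CCCCC/C(=C\Oc1cc(OC)cc(C)c1C(=O)OC)C(=O)C=[N+]=[N-] | intermediate
10 | ethoxyacetylene | CCOC#C | starting material
11 | methyl 4-methoxy-2-methyl-6-{[(1E)-4-oxo-2-pentylbuta-1,3-dien-1-yl]oxy}benzoate (vinylketene) | CCCCC/C(=C\Oc1cc(OC)cc(C)c1C(=O)OC)C=C=O | intermediate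
12 | methyl 2-{[(1E)-2-(2-ethoxy-4-oxocyclobut-2-en-1-yl)hept-1-en-1-yl]oxy}-4-methoxy-6-methylbenzoate (racemic) | CCCCC/C(=C\Oc1cc(OC)cc(C)c1C(=O)OC)C1C(=O)C=C1OCC | intermediate
13 | methyl 2-{[(1E,3E)-4-ethoxy-6-oxo-2-pentylhexa-1,3,5-trien-1-yl]oxy}-4-methoxy-6-methylbenzoate (dienylketene) | O=C=C/C(OCC)=C\C(CCCCC)=C\Oc1cc(OC)cc(C)c1C(=O)OC | intermediate
14 | methyl 2-[(4-ethoxy-6-oxo-2-pentylcyclohexa-2,4-dien-1-yl)oxy]-4-methoxy-6-methylbenzoate (racemic) | CCCCCC1=CC(OCC)=CC(=O)C1Oc1cc(OC)cc(C)c1C(=O)OC | intermediate
15 | methyl 2-(4-ethoxy-2-hydroxy-6-pentylphenoxy)-4-methoxy-6-methylbenzoate | CCCCCc1cc(OCC)cc(O)c1Oc1cc(OC)cc(C)c1C(=O)OC | intermediate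
16 | methyl 2-(2,4-diethoxy-6-pentylphenoxy)-4-methoxy-6-methylbenzoate | CCCCCc1cc(OCC)cc(OCC)c1Oc1cc(OC)cc(C)c1C(=O)OC | intermediate
17 | hexanoyl chloride | CCCCCC(Cl)=O | starting material
18 | N-methoxy-N-methylhexanamide | CCCCCC(=O)N(C)OC | intermediate
19 | methyl 2-(2,4-diethoxy-6-pentylphenoxy)-4-methoxy-6-(2-oxoheptyl)benzoate | CCCCCC(=O)Cc1cc(OC)cc(Oc2c(OCC)cc(OCC)cc2CCCCC)c1C(=O)OC | intermediate
20 | 8-(2,4-diethoxy-6-pentylphenoxy)-6-methoxy-3-pentyl-1H-isochromen-1-one | CCCCCc1cc2cc(OC)cc(Oc3c(OCC)cc(OCC)cc3CCCCC)c2c(=O)o1 | intermediate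
21 | 8-(2,4-dihydroxy-6-pentylphenoxy)-6-hydroxy-3-pentyl-1H-isochromen-1-one | CCCCCc1cc2cc(O)cc(Oc3c(O)cc(O)cc3CCCCC)c2c(=O)o1 | target

**Step count**

Total steps: 12. Longest linear sequence: 10 steps (steps 2–8 and 10–12, from allyl heptanoate 3).

**Steps most likely to fail**

Step 7. Trapping of the donor-substituted vinylketene by the alkyne may be slow, so that ketene oligomerisation or capture by the phenol product competes. Light-induced E-to-Z isomerisation of the enol ether may place the aryloxy group inward and stall the 6π closure, and the aryl vinyl ether may degrade photochemically. The fallback builds the diaryl ether by known cross-coupling; it sets out from 2 and comes back at 16.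
- Phenol 2 is converted with Tf2O and pyridine in CH2Cl2 into the aryl triflate methyl 4-methoxy-2-methyl-6-{[(trifluoromethyl)sulfonyl]oxy}benzoate F1.
- Separately, commercial olivetol (5-pentylbenzene-1,3-diol) is ethylated with EtI and K2CO3 in DMF to 1,3-diethoxy-5-pentylbenzene F2.
- Vilsmeier–Haack formylation (POCl3, DMF), para to one ethoxy group and ortho to the pentyl chain, gives 2,4-diethoxy-6-pentylbenzaldehyde F3.
- Dakin-type Baeyer–Villiger oxidation with mCPBA in CH2Cl2 gives 2,4-diethoxy-6-pentylphenyl formate F4, and NaOH in aqueous MeOH gives 2,4-diethoxy-6-pentylphenol F5.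
- Buchwald–Hartwig C–O coupling of F1 with F5 (Pd(OAc)2, 2-di-tert-butylphosphino-2',4',6'-triisopropylbiphenyl, K3PO4, toluene, 100 °C) should give 16, and the route continues with step 10.

Step 6. Diazomethane may add as a 1,3-dipole across the enoyl C=C (pyrazoline formation) faster than it is acylated, or the enol ether may lose its E geometry during acid chloride formation. The fallback is the detrifluoroacetylative diazo transfer made for α'-diazo enones; it sets out from 7 and comes back at 9.
- Acid 7 is converted through 8 with MeNHOMe·HCl and pyridine into the Weinreb amide methyl 4-methoxy-2-({(1E)-3-[methoxy(methyl)amino]-3-oxo-2-pentylprop-1-en-1-yl}oxy)-6-methylbenzoate F6.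
- MeMgBr in THF at −78 → 0 °C gives the methyl ketone methyl 4-methoxy-2-methyl-6-{[(1E)-3-oxo-2-pentylbut-1-en-1-yl]oxy}benzoate F7.
- LiN(SiMe3)2 in THF at −78 °C followed by CF3CO2CH2CF3 gives the trifluoroacetyl ketone methyl 4-methoxy-2-methyl-6-{[(1E)-6,6,6-trifluoro-3,5-dioxo-2-pentylhex-1-en-1-yl]oxy}benzoate F8.
- MsN3, Et3N and one equivalent of water in MeCN transfer the diazo group with loss of the trifluoroacetyl group to give 9.

Step 4. The hindered, hydrogen-bonded phenoxide may attack sulfur of the enol tosylate (sulfonyl transfer, returning the enolate of 4) instead of the β-carbon, or the addition may be too slow at a temperature the allyl ester tolerates. The fallback replaces the sulfonate by a vinylogous acid chloride; it sets out from 4 and comes back at 6.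
- Formyl ester 4 is treated with (COCl)2 and DMF in CH2Cl2 (Vilsmeier-type chlorination of the enol) to give allyl (2E)-3-chloro-2-pentylprop-2-enoate F9, of which either geometric isomer serves.
- Phenol 2 with K2CO3 and catalytic DABCO in MeCN at 60 °C displaces chloride by addition–elimination to give 6.

**Further compounds**

F1 | step 7 | methyl 4-methoxy-2-methyl-6-{[(trifluoromethyl)sulfonyl]oxy}benzoate | COC(=O)c1c(C)cc(OC)cc1OS(=O)(=O)C(F)(F)F
F2 | step 7 | 1,3-diethoxy-5-pentylbenzene | CCCCCc1cc(OCC)cc(OCC)c1
F3 | step 7 | 2,4-diethoxy-6-pentylbenzaldehyde | CCCCCc1cc(OCC)cc(OCC)c1C=O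
F4 | step 7 | 2,4-diethoxy-6-pentylphenyl formate | CCCCCc1cc(OCC)cc(OCC)c1OC=O
F5 | step 7 | 2,4-diethoxy-6-pentylphenol | CCCCCc1cc(OCC)cc(OCC)c1O
F6 | step 6 | methyl 4-methoxy-2-({(1E)-3-[methoxy(methyl)amino]-3-oxo-2-pentylprop-1-en-1-yl}oxy)-6-methylbenzoate | CCCCC/C(=C\Oc1cc(OC)cc(C)c1C(=O)OC)C(=O)N(C)OC
F7 | step 6 | methyl 4-methoxy-2-methyl-6-{[(1E)-3-oxo-2-pentylbut-1-en-1-yl]oxy}benzoate | CCCCC/C(=C\Oc1cc(OC)cc(C)c1C(=O)OC)C(C)=O
F8 | step 6 | methyl 4-methoxy-2-methyl-6-{[(1E)-6,6,6-trifluoro-3,5-dioxo-2-pentylhex-1-en-1-yl]oxy}benzoate | CCCCC/C(=C\Oc1cc(OC)cc(C)c1C(=O)OC)C(=O)CC(=O)C(F)(F)F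
F9 | step 4 | allyl (2E)-3-chloro-2-pentylprop-2-enoate | CCCCC/C(=C\Cl)C(=O)OCC=C
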